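**Assumption:** the biosynthesis is taken to be hydroperoxidation at C6 of an acyclic 2,5-dienoate side chain, then 6-exo conjugate addition of the hydroperoxide to the 2-methyl-2-enoate; chain atoms are numbered C1 (ester carbon) to C8 (CH2 on the ring).

**Retrosynthetic overview**
1. The 1,2-dioxane is the only ring made and it closes last: the O–C3 bond forms by an enantioselective 6-exo peroxy-Michael addition of a C6 tertiary hydroperoxide to the (E)-2-methyl-2-enoate, and C2 is set by the protonation that follows.
2. The C6–O bond comes from O2: Markovnikov hydroperoxidation of the C5=C6 olefin of a skipped diene ester.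
3. The enoate comes from cross-metathesis of a terminal olefin with methyl methacrylate; the C5=C6 olefin from a Wittig reaction at a methyl ketone.
4. The cyclohexenone ring is bought as dihydro-β-ionone and only oxidised at its allylic CH2.

**Route**

Step 1
Reactants: 1 dihydro-β-ionone [4-(2,6,6-trimethylcyclohex-1-en-1-yl)butan-2-one]
Product: 2 2,4,4-trimethyl-3-(3-oxobutyl)cyclohex-2-en-1-one
Conditions: Rh2(cap)4 (1 mol %, cap = caprolactamate), t-BuOOH (70% in water, 5 equiv), K2CO3 (0.5 equiv), CH2Cl2, rt
Reagents that add atoms: tert-butyl hydroperoxide, CC(C)(C)OO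
Why: Kharasch–Sosnovsky-type allylic oxidation through the tert-butylperoxyl radical chain; the tetrasubstituted olefin has only one ring allylic CH2, which gives the conjugated enone, while the side-chain allylic CH2 is shielded by the neighbouring quaternary carbon; no stereocentre is formed.

Step 2
Reactants: 2 2,4,4-trimethyl-3-(3-oxobutyl)cyclohex-2-en-1-one; 3 (but-3-en-1-yl)triphenylphosphonium bromide
Product: 5 2,4,4-trimethyl-3-(3-methylhepta-3,6-dien-1-yl)cyclohex-2-en-1-one (E/Z mixture), via butenylidene ylide 4 (not isolated)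
Conditions: 3, NaN(SiMe3)2, THF, 0 °C; then 2, −78 °C to rt
Reagents that add atoms: none
Why: Wittig olefination in which the non-stabilised ylide attacks the unhindered saturated methyl ketone faster than the conjugated, α-methylated ring enone; the E/Z ratio of the new C5=C6 olefin is irrelevant because step 4 erases it, and no stereocentre is formed.

Step 3
Reactants: 5 2,4,4-trimethyl-3-(3-methylhepta-3,6-dien-1-yl)cyclohex-2-en-1-one; 6 methyl methacrylate
Product: 7 methyl (2E)-2,6-dimethyl-8-(2,6,6-trimethyl-3-oxocyclohex-1-en-1-yl)octa-2,5-dienoate (5E/5Z mixture)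
Conditions: 6 (10 equiv), second-generation Hoveyda–Grubbs catalyst (5 mol %), 1,4-benzoquinone (10 mol %), CH2Cl2, 40 °C
Reagents that add atoms: none
Why: Olefin cross-metathesis in which only the terminal vinyl group engages the ruthenium carbene (the tri- and tetrasubstituted olefins are inert), excess methacrylate suppresses homodimerisation, the trisubstituted enoate forms as the E isomer, and benzoquinone suppresses isomerisation of the skipped diene.

Step 4
Reactants: 7 methyl (2E)-2,6-dimethyl-8-(2,6,6-trimethyl-3-oxocyclohex-1-en-1-yl)octa-2,5-dienoate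
Product: 8 methyl (2E)-2,6-dimethyl-6-(triethylsilylperoxy)-8-(2,6,6-trimethyl-3-oxocyclohex-1-en-1-yl)oct-2-enoate (racemic)
Conditions: Co(thd)2 (5 mol %, thd = 2,2,6,6-tetramethylheptane-3,5-dionate), O2 (1 atm), Et3SiH (2 equiv), ClCH2CH2Cl, rt
Reagents that add atoms: dioxygen, O=O; triethylsilane, CC[SiH](CC)CC
Why: Isayama–Mukaiyama peroxidation (cobalt hydride hydrogen-atom transfer): H• goes to C5 of the electron-rich trisubstituted olefin far faster than to the enoate or the hindered tetrasubstituted enone, and the tertiary C6 radical is trapped by O2 and silylated; C6 forms as a racemate because the planar radical is trapped on both faces, and both C5=C6 isomers converge on the same product.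

Step 5
Reactants: 8 methyl (2E)-2,6-dimethyl-6-(triethylsilylperoxy)-8-(2,6,6-trimethyl-3-oxocyclohex-1-en-1-yl)oct-2-enoate
Product: 10 diacarperoxide A, via hydroperoxide 9 (not isolated)
Conditions: HCl (2 mol %), MeOH, 0 °C, evaporation from toluene; then tert-leucine-derived iminophosphorane–thiourea catalyst [from P(4-MeOC6H4)3, 10 mol %], toluene, −20 °C; AcOH quench, silica chromatography
Reagents that add atoms: none
Why: Proposed new method: after acid methanolysis of the silyl peroxide, the iminophosphorane deprotonates the tertiary hydroperoxide while the thiourea binds the ester carbonyl, so the peroxide anion adds 6-exo to the Re face of C3 of the E-enoate (sets 3R; the fully substituted enone β-carbon is too hindered to compete), and the iminophosphonium N–H, still hydrogen-bonded to the new peroxide oxygens, protonates the enolate on the same side (Si face of C2, net syn addition, sets 2R) before Weitz–Scheffer epoxide closure can occur; the catalyst enantiomer giving Re attack is identified in the first run; C6 is not influenced by the catalyst, so one enantiomer of 9 gives 10 and the other gives its 6S epimer (about 1:1, at most 50% of 10), and C6 is fixed only by separating these diastereomers on silica; closest known reactions are the iminophosphorane-catalysed enantioselective intramolecular oxa-Michael addition of alcohols to unsaturated esters and the amine-mediated peroxy-Michael closure of hydroperoxy enoates to 1,2-dioxanes.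

**Compound list**
1 | dihydro-β-ionone, 4-(2,6,6-trimethylcyclohex-1-en-1-yl)butan-2-one | CC(=O)CCC1=C(C)CCCC1(C)C | starting material
2 | 2,4,4-trimethyl-3-(3-oxobutyl)cyclohex-2-en-1-one | CC(=O)CCC1=C(C)C(=O)CCC1(C)C | intermediate
3 | (but-3-en-1-yl)triphenylphosphonium bromide | C=CCC[P+](c1ccccc1)(c1ccccc1)c1ccccc1.[Br-] | starting material
4 | but-3-enylidene(triphenyl)phosphorane (not isolated) | C=CCC=P(c1ccccc1)(c1ccccc1)c1ccccc1 | intermediate
5 | 2,4,4-trimethyl-3-(3-methylhepta-3,6-dien-1-yl)cyclohex-2-en-1-one (E/Z mixture) | C=CCC=C(C)CCC1=C(C)C(=O)CCC1(C)C | intermediate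
6 | methyl methacrylate | C=C(C)C(=O)OC | starting material
7 | methyl (2E)-2,6-dimethyl-8-(2,6,6-trimethyl-3-oxocyclohex-1-en-1-yl)octa-2,5-dienoate (5E/5Z mixture) | COC(=O)/C(C)=C/CC=C(C)CCC1=C(C)C(=O)CCC1(C)C | intermediate
8 | methyl (2E)-2,6-dimethyl-6-(triethylsilylperoxy)-8-(2,6,6-trimethyl-3-oxocyclohex-1-en-1-yl)oct-2-enoate (racemic) | COC(=O)/C(C)=C/CCC(C)(OO[Si](CC)(CC)CC)CCC1=C(C)C(=O)CCC1(C)C | intermediate
9 | methyl (2E)-6-hydroperoxy-2,6-dimethyl-8-(2,6,6-trimethyl-3-oxocyclohex-1-en-1-yl)oct-2-enoate (racemic, not isolated) | COC(=O)/C(C)=C/CCC(C)(OO)CCC1=C(C)C(=O)CCC1(C)C | intermediate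
10 | diacarperoxide A, methyl (2R)-2-{(3R,6R)-6-methyl-6-[2-(2,6,6-trimethyl-3-oxocyclohex-1-en-1-yl)ethyl]-1,2-dioxan-3-yl}propanoate | COC(=O)[C@H](C)[C@H]1CC[C@@](C)(CCC2=C(C)C(=O)CCC2(C)C)OO1 | target

**Total step count:** 5. **Longest linear sequence:** 5 steps (from 1).

**Three steps most likely to fail**

Step 5. The enantioselective peroxy-Michael closure is new. The hindered α-methyl enoate may react slowly, the enolate may be protonated on the other face (giving the C2 epimer) or close to an epoxide, and C6 is not controlled. The fallback sets out from 5 and comes back at 10. It moves the same ring closure to a thioester, a stronger Michael acceptor for which hydrogen-bond (amine–squaramide) catalysis of oxa-Michael ring closures is established. Cross-metathesis of 5 with S-ethyl 2-methylprop-2-enethioate F1 (made from methacryloyl chloride and ethanethiol) gives S-ethyl (2E)-2,6-dimethyl-8-(2,6,6-trimethyl-3-oxocyclohex-1-en-1-yl)octa-2,5-dienethioate F2. The hydroperoxidation of step 4 then gives S-ethyl (2E)-2,6-dimethyl-6-(triethylsilylperoxy)-8-(2,6,6-trimethyl-3-oxocyclohex-1-en-1-yl)oct-2-enethioate F3. Acid methanolysis frees S-ethyl (2E)-6-hydroperoxy-2,6-dimethyl-8-(2,6,6-trimethyl-3-oxocyclohex-1-en-1-yl)oct-2-enethioate F4, which a cinchona amine–squaramide catalyst closes to S-ethyl (2R)-2-{(3R,6R)-6-methyl-6-[2-(2,6,6-trimethyl-3-oxocyclohex-1-en-1-yl)ethyl]-1,2-dioxan-3-yl}propanethioate F5, the 6S epimer again being removed on silica. AgOCOCF3 in methanol converts F5 into 10.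

Step 4. Hydrogen-atom transfer may also touch the enoate or abstract the doubly allylic C4–H, and cobalt residues can destroy peroxide. The fallback sets out from 7 and comes back at 9, the hydroperoxide that step 5 passes through. It replaces the radical addition by an ionic Markovnikov addition: 50% H2O2 with catalytic H2SO4 at 0 °C protonates C5 of the trisubstituted olefin and H2O2 captures the C6 cation, while the conjugated enoate and enone olefins are too electron-poor to be protonated. No new compound is made (F0).

Step 2. The ylide must choose the methyl ketone over the ring enone and may simply enolise the diketone. The fallback sets out from 1 and comes back at 9. It forms the C5–C6 bond by carbonyl addition before the ring is oxidised. Commercial but-3-enylmagnesium bromide adds to 1 to give 3-methyl-1-(2,6,6-trimethylcyclohex-1-en-1-yl)hept-6-en-3-ol F6. The allylic oxidation of step 1 then gives 3-(3-hydroxy-3-methylhept-6-en-1-yl)-2,4,4-trimethylcyclohex-2-en-1-one F7, and cross-metathesis with 6 gives methyl (2E)-6-hydroxy-2,6-dimethyl-8-(2,6,6-trimethyl-3-oxocyclohex-1-en-1-yl)oct-2-enoate F8. Finally 50% H2O2 with catalytic H2SO4 exchanges the tertiary hydroxyl for a hydroperoxide through the C6 cation and delivers 9.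

**Further compounds**
F1 | step 5 | S-ethyl 2-methylprop-2-enethioate | CCSC(=O)C(C)=C
F2 | step 5 | S-ethyl (2E)-2,6-dimethyl-8-(2,6,6-trimethyl-3-oxocyclohex-1-en-1-yl)octa-2,5-dienethioate (5E/5Z mixture) | CCSC(=O)/C(C)=C/CC=C(C)CCC1=C(C)C(=O)CCC1(C)C
F3 | step 5 | S-ethyl (2E)-2,6-dimethyl-6-(triethylsilylperoxy)-8-(2,6,6-trimethyl-3-oxocyclohex-1-en-1-yl)oct-2-enethioate (racemic) | CCSC(=O)/C(C)=C/CCC(C)(OO[Si](CC)(CC)CC)CCC1=C(C)C(=O)CCC1(C)C
F4 | step 5 | S-ethyl (2E)-6-hydroperoxy-2,6-dimethyl-8-(2,6,6-trimethyl-3-oxocyclohex-1-en-1-yl)oct-2-enethioate (racemic) | CCSC(=O)/C(C)=C/CCC(C)(OO)CCC1=C(C)C(=O)CCC1(C)C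
F5 | step 5 | S-ethyl (2R)-2-{(3R,6R)-6-methyl-6-[2-(2,6,6-trimethyl-3-oxocyclohex-1-en-1-yl)ethyl]-1,2-dioxan-3-yl}propanethioate | CCSC(=O)[C@H](C)[C@H]1CC[C@@](C)(CCC2=C(C)C(=O)CCC2(C)C)OO1
F0 | step 4 | none | none
F6 | step 2 | 3-methyl-1-(2,6,6-trimethylcyclohex-1-en-1-yl)hept-6-en-3-ol (racemic) | C=CCCC(C)(O)CCC1=C(C)CCCC1(C)C
F7 | step 2 | 3-(3-hydroxy-3-methylhept-6-en-1-yl)-2,4,4-trimethylcyclohex-2-en-1-one (racemic) | C=CCCC(C)(O)CCC1=C(C)C(=O)CCC1(C)C
F8 | step 2 | methyl (2E)-6-hydroxy-2,6-dimethyl-8-(2,6,6-trimethyl-3-oxocyclohex-1-en-1-yl)oct-2-enoate (racemic) | COC(=O)/C(C)=C/CCC(C)(O)CCC1=C(C)C(=O)CCC1(C)C
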